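**Retrosynthetic overview**
1. Last disconnections: the three O-benzyl groups (hydrogenolysis) and the two side-chain acetates (methanolysis), which lead back to a fully protected flavone.
2. Key disconnection C2 (ring C)–C1' (ring B): one-pot dehydrogenation/oxidative boron-Heck arylation of 5,7-bis(benzyloxy)chroman-4-one (ring C at the saturated level) with a ring B pinacol boronate that already carries the complete (1R,2R) side chain. Ring C is aromatised in the same flask.
3. Enabling feature: in ring C, C2 is the β-carbon of the vinylogous ester O1–C2=C3–C4=O and, in the dihydro form, C3 is an enolisable CH2 next to the C4 ketone. Divalent palladium can therefore unveil C2=C3, deliver the aryl group to C2 only and re-aromatise. On ring B the boron-bearing C1' lies between two C–H (C2', C6'), the methoxy groups being meta.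
4. Side chain: both stereocentres (threo, 7''R,8''R) come from one dynamic kinetic resolution by asymmetric transfer hydrogenation of a racemic α-aryloxy β-keto ester, made by crossed Claisen acylation of the aryloxyacetate of 4-bromo-2,6-dimethoxyphenol.
5. Ring order: ring A, ring B and the side-chain arene are bought as arenes; ring C is closed on phloroglucinol (Friedel–Crafts acylation, then O-alkylative closure) and is the last ring to become aromatic (key step).

Key step: step 9

Remark: 4-bromo-2,6-dimethoxyphenol, ethyl bromoacetate, 4-(benzyloxy)benzoyl chloride, phloroglucinol and 3-chloropropanoic acid are taken as commercial. C7'' is the benzylic carbinol carbon and C8'' the aryloxy-bearing carbon of the side chain. The syn preference of the transfer hydrogenation in step 3 is assumed to carry over from α-alkoxy to α-aryloxy β-keto esters.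

**Route**

Step 1
Reactants: 1 4-bromo-2,6-dimethoxyphenol; 2 ethyl bromoacetate
Product: 3 ethyl 2-(4-bromo-2,6-dimethoxyphenoxy)acetate
Conditions: K2CO3, acetone, reflux
Reagents that add atoms: none
Why: Williamson ether synthesis, in which the hindered but nucleophilic 2,6-dimethoxyphenoxide displaces bromide from the primary, carbonyl-activated carbon of 2 by SN2.

Step 2
Reactants: 3 ethyl 2-(4-bromo-2,6-dimethoxyphenoxy)acetate; 4 4-(benzyloxy)benzoyl chloride
Product: 5 ethyl 3-[4-(benzyloxy)phenyl]-2-(4-bromo-2,6-dimethoxyphenoxy)-3-oxopropanoate (racemic)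
Conditions: LiN(SiMe3)2 (2.2 equiv), THF, −78 °C; then 4, −78 → −40 °C; aq. NH4Cl
Reagents that add atoms: none
Why: Crossed Claisen C-acylation of the lithium ester enolate by the acid chloride, the second equivalent of base storing the more acidic β-keto ester as its enolate so that proton transfer and double acylation are suppressed; the new α-centre is deliberately left racemic and labile.

Step 3
Reactants: 5 ethyl 3-[4-(benzyloxy)phenyl]-2-(4-bromo-2,6-dimethoxyphenoxy)-3-oxopropanoate (racemic)
Product: 6 ethyl (2S,3R)-3-[4-(benzyloxy)phenyl]-2-(4-bromo-2,6-dimethoxyphenoxy)-3-hydroxypropanoate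
Conditions: RuCl[(S,S)-TsDPEN](p-cymene) (2 mol%), HCO2H/Et3N (5:2), CH2Cl2, 30 °C
Reagents that add atoms: none
Why: Noyori-type asymmetric transfer hydrogenation with dynamic kinetic resolution, in which C2 racemises through the enol under Et3N faster than the ketone is reduced, the (S,S)-catalyst delivers hydride to the ketone face fixed by the aryl/η6-arene contact to give the (3R)-carbinol, and the C2 epimer leading to the syn (2S,3R) product should be reduced faster, as known for α-alkoxy β-keto esters.

Step 4
Reactants: 6 ethyl (2S,3R)-3-[4-(benzyloxy)phenyl]-2-(4-bromo-2,6-dimethoxyphenoxy)-3-hydroxypropanoate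
Product: 7 (1R,2R)-1-[4-(benzyloxy)phenyl]-2-(4-bromo-2,6-dimethoxyphenoxy)propane-1,3-diol
Conditions: LiBH4, THF, 0 °C → rt
Reagents that add atoms: none
Why: Chemoselective borohydride reduction of the activated α-aryloxy ester at low temperature outruns retro-aldol or enolisation, so neither stereocentre is touched (the descriptor at the aryloxy carbon changes from S to R only because CH2OH ranks below the carbinol carbon).

Step 5
Reactants: 7 (1R,2R)-1-[4-(benzyloxy)phenyl]-2-(4-bromo-2,6-dimethoxyphenoxy)propane-1,3-diol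
Product: 8 (1R,2R)-1-[4-(benzyloxy)phenyl]-2-(4-bromo-2,6-dimethoxyphenoxy)propane-1,3-diyl diacetate
Conditions: Ac2O, pyridine, DMAP (cat.), CH2Cl2, rt
Reagents that add atoms: acetic anhydride CC(=O)OC(C)=O
Why: DMAP-catalysed acylation masks both alcohols as acetates, which are inert to the palladium/O2 conditions of step 9 and are later removed by base without any acid that could ionise the benzylic centre.

Step 6
Reactants: 8 (1R,2R)-1-[4-(benzyloxy)phenyl]-2-(4-bromo-2,6-dimethoxyphenoxy)propane-1,3-diyl diacetate
Product: 9 (1R,2R)-1-[4-(benzyloxy)phenyl]-2-[2,6-dimethoxy-4-(4,4,5,5-tetramethyl-1,3,2-dioxaborolan-2-yl)phenoxy]propane-1,3-diyl diacetate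
Conditions: B2pin2, PdCl2(dppf) (cat.), KOAc, 1,4-dioxane, 90 °C
Reagents that add atoms: bis(pinacolato)diboron CC1(C)OB(OC1(C)C)B1OC(C)(C)C(C)(C)O1
Why: Miyaura borylation (oxidative addition of zerovalent palladium into Ar–Br, acetate-assisted transmetalation with the diboron, reductive elimination), with KOAc too weak a base to cleave the acetates or start Suzuki homocoupling.

Step 7
Reactants: 10 phloroglucinol; 11 3-chloropropanoic acid
Product: 13 5,7-dihydroxychroman-4-one, via chloroketone 12 (not isolated)
Conditions: CF3SO3H, 80 °C; then 2 M aq. NaOH, 0 °C → rt; then aq. HCl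
Reagents that add atoms: none
Why: Friedel–Crafts acylation of the symmetrical triphenol by the acylium ion formed in CF3SO3H, followed by intramolecular Williamson O-alkylation (6-exo-tet) of an ortho phenoxide on the primary chloride, which closes ring C with no regiochemical issue.

Step 8
Reactants: 13 5,7-dihydroxychroman-4-one
Product: 14 5,7-bis(benzyloxy)chroman-4-one
Conditions: BnBr (2.5 equiv), K2CO3, DMF, 70 °C
Reagents that add atoms: benzyl bromide BrCc1ccccc1
Why: Williamson benzylation, forced with excess bromide in warm DMF so that the hydrogen-bonded 5-OH is also capped and the peri hydroxy-ketone pair cannot chelate palladium in step 9.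

Step 9
Reactants: 14 5,7-bis(benzyloxy)chroman-4-one; 9 (1R,2R)-1-[4-(benzyloxy)phenyl]-2-[2,6-dimethoxy-4-(4,4,5,5-tetramethyl-1,3,2-dioxaborolan-2-yl)phenoxy]propane-1,3-diyl diacetate
Product: 17 (1R,2R)-1-[4-(benzyloxy)phenyl]-2-{4-[5,7-bis(benzyloxy)-4-oxo-4H-chromen-2-yl]-2,6-dimethoxyphenoxy}propane-1,3-diyl diacetate, via chromone 15 (not isolated), via flavanone 16 (not isolated)
Conditions: Pd(O2CCF3)2 (15 mol%), 5-nitro-1,10-phenanthroline (20 mol%), O2 (1 atm), DMSO, 100 °C; 14 in excess (1.5 equiv), 9 added in portions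
Reagents that add atoms: none
Why: The divalent palladium trifluoroacetate/phenanthroline catalyst palladates the enol of 14 at C3 and β-hydride eliminates to chromone 15; transmetalation of 9 then gives an aryl–palladium species that adds across C2=C3 with aryl on C2 and palladium on C3, and the C3-palladium enolate either epimerises through its oxygen-bound form and undergoes syn β-hydride elimination or is protonated to flavanone 16, which the same catalyst dehydrogenates, O2 reoxidising zerovalent palladium each time. The closest known reaction type is the one-pot dehydrogenation/oxidative boron-Heck coupling of chroman-4-ones with aryl pinacol boronates, which itself rests on the oxidative Heck and conjugate arylation of chromones. No ring is closed: ring C is carried as the saturated dihydropyranone and is aromatised to the 4-pyranone here. No stereocentre is created, since C2 of 16 is sp3 only transiently and both epimers converge on planar 17, and the acetate-masked side-chain centres have neither an acidic C–H nor a free carbinol open to palladium-mediated oxidation. The step needs C2 over C3 regioselectivity, which the polarisation of the vinylogous ester O1–C2=C3–C4=O secures (aryl to the β-carbon, palladium α to the carbonyl). It also needs carbopalladation to outrun homocoupling and protodeboronation of 9, which is helped by the unhindered boron-bearing carbon (two ortho C–H, both methoxy groups meta), by portionwise addition of 9 and by the excess of cheap 14.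

Step 10
Reactants: 17 (1R,2R)-1-[4-(benzyloxy)phenyl]-2-{4-[5,7-bis(benzyloxy)-4-oxo-4H-chromen-2-yl]-2,6-dimethoxyphenoxy}propane-1,3-diyl diacetate
Product: 18 5,7-bis(benzyloxy)-2-(4-{[(1R,2R)-1-[4-(benzyloxy)phenyl]-1,3-dihydroxypropan-2-yl]oxy}-3,5-dimethoxyphenyl)-4H-chromen-4-one
Conditions: K2CO3 (0.3 equiv), MeOH/THF (1:1), 0 °C → rt
Reagents that add atoms: none
Why: Base-catalysed (Zemplén-type) transesterification cleaves both acetates by acyl–oxygen scission, so both centres keep their configuration, and because the para phenol is still benzylated no quinone methide can form from the benzylic acetate.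

Step 11
Reactants: 18 5,7-bis(benzyloxy)-2-(4-{[(1R,2R)-1-[4-(benzyloxy)phenyl]-1,3-dihydroxypropan-2-yl]oxy}-3,5-dimethoxyphenyl)-4H-chromen-4-one
Product: 19 2-(4-{[(1R,2R)-1,3-dihydroxy-1-(4-hydroxyphenyl)propan-2-yl]oxy}-3,5-dimethoxyphenyl)-5,7-dihydroxy-4H-chromen-4-one (CNP0133235.3)
Conditions: H2 (1 atm), 10% Pd/C, THF/MeOH (1:1), rt, stopped at full debenzylation
Reagents that add atoms: none
Why: Catalytic hydrogenolysis of the three aryl benzyl ethers under neutral conditions should be faster than reduction of the flavone C2=C3 bond or hydrogenolysis of the benzylic C–OH, and nothing present can epimerise the side chain.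

**Compound list**
1 | 4-bromo-2,6-dimethoxyphenol | COc1cc(Br)cc(OC)c1O | starting material
2 | ethyl bromoacetate | CCOC(=O)CBr | starting material
3 | ethyl 2-(4-bromo-2,6-dimethoxyphenoxy)acetate | CCOC(=O)COc1c(OC)cc(Br)cc1OC | intermediate
4 | 4-(benzyloxy)benzoyl chloride | O=C(Cl)c1ccc(OCc2ccccc2)cc1 | starting material
5 | ethyl 3-[4-(benzyloxy)phenyl]-2-(4-bromo-2,6-dimethoxyphenoxy)-3-oxopropanoate (racemic) | COc1cc(Br)cc(OC)c1OC(C(=O)OCC)C(=O)c1ccc(OCc2ccccc2)cc1 | intermediate
6 | ethyl (2S,3R)-3-[4-(benzyloxy)phenyl]-2-(4-bromo-2,6-dimethoxyphenoxy)-3-hydroxypropanoate | COc1cc(Br)cc(OC)c1O[C@H](C(=O)OCC)[C@H](O)c1ccc(OCc2ccccc2)cc1 | intermediate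
7 | (1R,2R)-1-[4-(benzyloxy)phenyl]-2-(4-bromo-2,6-dimethoxyphenoxy)propane-1,3-diol | COc1cc(Br)cc(OC)c1O[C@H](CO)[C@H](O)c1ccc(OCc2ccccc2)cc1 | intermediate
8 | (1R,2R)-1-[4-(benzyloxy)phenyl]-2-(4-bromo-2,6-dimethoxyphenoxy)propane-1,3-diyl diacetate | COc1cc(Br)cc(OC)c1O[C@H](COC(C)=O)[C@H](OC(C)=O)c1ccc(OCc2ccccc2)cc1 | intermediate
9 | (1R,2R)-1-[4-(benzyloxy)phenyl]-2-[2,6-dimethoxy-4-(4,4,5,5-tetramethyl-1,3,2-dioxaborolan-2-yl)phenoxy]propane-1,3-diyl diacetate | COc1cc(B2OC(C)(C)C(C)(C)O2)cc(OC)c1O[C@H](COC(C)=O)[C@H](OC(C)=O)c1ccc(OCc2ccccc2)cc1 | intermediate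
10 | phloroglucinol (benzene-1,3,5-triol) | Oc1cc(O)cc(O)c1 | starting material
11 | 3-chloropropanoic acid | OC(=O)CCCl | starting material
12 | 3-chloro-1-(2,4,6-trihydroxyphenyl)propan-1-one | O=C(CCCl)c1c(O)cc(O)cc1O | intermediate
13 | 5,7-dihydroxychroman-4-one | O=C1CCOc2cc(O)cc(O)c12 | intermediate
14 | 5,7-bis(benzyloxy)chroman-4-one | O=C1CCOc2cc(OCc3ccccc3)cc(OCc3ccccc3)c12 | intermediate
15 | 5,7-bis(benzyloxy)-4H-chromen-4-one | O=c1ccoc2cc(OCc3ccccc3)cc(OCc3ccccc3)c12 | intermediate
16 | (1R,2R)-1-[4-(benzyloxy)phenyl]-2-{4-[5,7-bis(benzyloxy)-4-oxochroman-2-yl]-2,6-dimethoxyphenoxy}propane-1,3-diyl diacetate, mixture of the two C2 epimers of the chromanone ring | COc1cc(C2CC(=O)c3c(OCc4ccccc4)cc(OCc4ccccc4)cc3O2)cc(OC)c1O[C@H](COC(C)=O)[C@H](OC(C)=O)c1ccc(OCc2ccccc2)cc1 | intermediate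
17 | (1R,2R)-1-[4-(benzyloxy)phenyl]-2-{4-[5,7-bis(benzyloxy)-4-oxo-4H-chromen-2-yl]-2,6-dimethoxyphenoxy}propane-1,3-diyl diacetate | COc1cc(-c2cc(=O)c3c(OCc4ccccc4)cc(OCc4ccccc4)cc3o2)cc(OC)c1O[C@H](COC(C)=O)[C@H](OC(C)=O)c1ccc(OCc2ccccc2)cc1 | intermediate
18 | 5,7-bis(benzyloxy)-2-(4-{[(1R,2R)-1-[4-(benzyloxy)phenyl]-1,3-dihydroxypropan-2-yl]oxy}-3,5-dimethoxyphenyl)-4H-chromen-4-one | COc1cc(-c2cc(=O)c3c(OCc4ccccc4)cc(OCc4ccccc4)cc3o2)cc(OC)c1O[C@H](CO)[C@H](O)c1ccc(OCc2ccccc2)cc1 | intermediate
19 | 2-(4-{[(1R,2R)-1,3-dihydroxy-1-(4-hydroxyphenyl)propan-2-yl]oxy}-3,5-dimethoxyphenyl)-5,7-dihydroxy-4H-chromen-4-one | COc1cc(-c2cc(=O)c3c(O)cc(O)cc3o2)cc(OC)c1O[C@H](CO)[C@H](O)c1ccc(O)cc1 | target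

**Count**
Total steps: 11. Longest linear sequence: 9 (steps 1, 2, 3, 4, 5, 6, 9, 10, 11).

**Steps most likely to fail**

1. Step 9. The electron-rich boronate may be consumed by oxidative homocoupling, protodeboronation or peroxide-mediated hydroxylation faster than it is carbopalladated, or the sequence may stall before the second dehydrogenation. The fallback sets out from 14 and 9 and returns at 17, forming the same bond in three separate redox events. Compound 14 is dehydrogenated alone with 2-iodoxybenzoic acid (DMSO, 80 °C) and chromone 15 is isolated. Redox-neutral conjugate addition of 9 catalysed by [Rh(OH)(cod)]2 (dioxane/H2O, 60 °C, no added base, so the acetates and the pyranone ring stay intact) should give flavanone 16, isolated as its epimer mixture. Iodine in pyridine at 90 °C then dehydrogenates both epimers to 17.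

2. Step 3. Discrimination between the syn and anti transition states may be poor with the bulky 2,6-dimethoxyaryloxy group, or racemisation of C2 may be slower than reduction. The fallback sets out from 3 and returns at 7 with auxiliary control instead of catalyst control. Saponification of 3 (LiOH, THF/H2O) gives 2-(4-bromo-2,6-dimethoxyphenoxy)acetic acid F1. Mixed-anhydride activation (pivaloyl chloride, Et3N, THF, −20 °C) and addition of (S)-4-benzyloxazolidin-2-one with LiCl gives (S)-4-benzyl-3-[2-(4-bromo-2,6-dimethoxyphenoxy)acetyl]oxazolidin-2-one F2. An Evans syn-aldol reaction (Bu2BOTf, iPr2NEt, CH2Cl2, −78 → 0 °C, then 4-(benzyloxy)benzaldehyde) through the boron Z-enolate and a chair transition state should give (S)-4-benzyl-3-[(2S,3R)-3-[4-(benzyloxy)phenyl]-2-(4-bromo-2,6-dimethoxyphenoxy)-3-hydroxypropanoyl]oxazolidin-2-one F3. Reductive removal of the auxiliary with LiBH4 (THF, trace H2O, 0 °C) delivers diol 7 directly.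

3. Step 2. The enolate may be acylated on oxygen or twice on carbon, or may be quenched by proton transfer from the product. The fallback sets out from 4 and 1 and returns at 5, making the C–O bond last instead of the C–C bond. Acylation of potassium ethyl malonate with 4 (MgCl2, Et3N, MeCN, then aqueous acid with loss of CO2) gives ethyl 3-[4-(benzyloxy)phenyl]-3-oxopropanoate F4. Bromination with N-bromosuccinimide (cat. NH4OAc, Et2O, rt) gives ethyl 3-[4-(benzyloxy)phenyl]-2-bromo-3-oxopropanoate F5. SN2 displacement by phenol 1 (K2CO3, acetone, rt) gives 5.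

**Further compounds**
F0 | step 9 | none | none
F1 | step 3 | 2-(4-bromo-2,6-dimethoxyphenoxy)acetic acid | COc1cc(Br)cc(OC)c1OCC(=O)O
F2 | step 3 | (S)-4-benzyl-3-[2-(4-bromo-2,6-dimethoxyphenoxy)acetyl]oxazolidin-2-one | COc1cc(Br)cc(OC)c1OCC(=O)N1[C@@H](Cc2ccccc2)COC1=O
F3 | step 3 | (S)-4-benzyl-3-[(2S,3R)-3-[4-(benzyloxy)phenyl]-2-(4-bromo-2,6-dimethoxyphenoxy)-3-hydroxypropanoyl]oxazolidin-2-one | COc1cc(Br)cc(OC)c1O[C@H](C(=O)N1[C@@H](Cc2ccccc2)COC1=O)[C@H](O)c1ccc(OCc2ccccc2)cc1
F4 | step 2 | ethyl 3-[4-(benzyloxy)phenyl]-3-oxopropanoate | CCOC(=O)CC(=O)c1ccc(OCc2ccccc2)cc1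
F5 | step 2 | ethyl 3-[4-(benzyloxy)phenyl]-2-bromo-3-oxopropanoate (racemic) | CCOC(=O)C(Br)C(=O)c1ccc(OCc2ccccc2)cc1
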